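**Assumption:** Hansfordiol B has no stereocentre (it is achiral), so no enantiomer question arises. Cyclohexadecanone (macrocyclic musk ketone) and 5-bromoresorcinol are taken as commercial.

## Retrosynthetic overview

1. Target 11 ⇒ diacetate 10 by mild acetate methanolysis.
2. Key disconnection: the aryl–CH2 bond and the distant methyl ketone are both traced back to one ring C–C bond, so 10 ⇒ aryl bromide 7 + 1-methylcyclohexadecan-1-ol 4 (redox-neutral ring-opening arylation via alkoxyl-radical β-scission and Ni capture).
3. 4 ⇒ cyclohexadecanone 1 + MeMgBr 2; 7 ⇒ 5-bromoresorcinol 5 + Ac2O 6.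
4. Rings: none is formed. The arene is bought, and the only ring event is the opening of the C16 carbocycle, which delivers the whole C17 chain with the ketone already in place.
5. Deliberately avoided: the usual 3,5-dimethoxybenzaldehyde Wittig (or benzylic alkylation) / hydrogenation / BBr3 sequence on a linear chain.

## Route

Step 1
Reactants: 1 cyclohexadecanone; 2 methylmagnesium bromide
Product: 4 1-methylcyclohexadecan-1-ol, via bromomagnesium 1-methylcyclohexadecan-1-olate 3 (not isolated)
Conditions: MeMgBr (1.5 equiv), THF, 0 °C → rt; then sat. aq NH4Cl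
Reagents that add atoms: methylmagnesium bromide (2), C[Mg]Br
Why: Grignard 1,2-addition to an unhindered macrocyclic ketone gives the tertiary alcohol; the new carbinol carbon carries two identical ring arms and is not a stereocentre.

Step 2
Reactants: 5 5-bromobenzene-1,3-diol (5-bromoresorcinol); 6 acetic anhydride
Product: 7 5-bromo-1,3-phenylene diacetate
Conditions: Ac2O (2.5 equiv), pyridine, DMAP (cat.), CH2Cl2, 0 °C → rt
Reagents that add atoms: acetic anhydride (6), CC(=O)OC(C)=O
Why: DMAP-catalysed O-acetylation of both phenols; the acetates make the arene electron-poor (hard to oxidise in step 3, fast oxidative addition) and come off later without touching the ketone.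

Step 3
Reactants: 4 1-methylcyclohexadecan-1-ol (1.5 equiv); 7 5-bromo-1,3-phenylene diacetate (1.0 equiv)
Product: 10 5-(16-oxoheptadecyl)-1,3-phenylene diacetate, via 1-methylcyclohexadecyloxyl radical 8 (not isolated), via 16-oxoheptadecyl radical 9 (not isolated)
Conditions: [Ir(dF(CF3)ppy)2(5,5′-d(CF3)bpy)]PF6 (2 mol%), NiBr2·glyme (10 mol%), dtbbpy (12 mol%), 2,4,6-collidine (2 equiv), PhCF3/MeCN 3:1, 450 nm LEDs, 30 °C, Ar
Reagents that add atoms: none
Why: Proposed new method: excited Ir(III) plus collidine remove H+/e− from the O–H of 4 by concerted PCET to give alkoxyl radical 8, β-scission of a ring C–C bond (primary alkyl radical strongly preferred over methyl loss, two equivalent ring bonds) opens the macrocycle to the remote radical 9 with the methyl ketone already formed, and 9 is captured by (dtbbpy)Ni(Ar)Br and reductively eliminated from Ni(III) with Ir(II) closing a Ni(I)/Ni(III) cycle; the closest known reaction types are PCET ring-opening of unactivated tertiary cycloalkanols and photoredox/nickel ring-opening (remote) arylation of tertiary cycloalkanols with aryl bromides, extended here to a macrocyclic 1-methylcycloalkanol.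

Step 4
Reactants: 10 5-(16-oxoheptadecyl)-1,3-phenylene diacetate
Product: 11 Hansfordiol B, 5-(16-oxoheptadecyl)benzene-1,3-diol
Conditions: K2CO3 (0.2 equiv), degassed MeOH, 0 °C → rt, Ar; then dilute aq HCl to pH 5
Reagents that add atoms: none
Why: Base-catalysed transesterification (Zemplén-type methanolysis) of the two aryl acetates is fast at or below room temperature, where the unactivated methyl ketone does not undergo aldol chemistry; no stereocentre is involved.

## Compound list

1 | cyclohexadecanone | O=C1CCCCCCCCCCCCCCC1 | starting material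
2 | methylmagnesium bromide | C[Mg]Br | starting material
3 | bromomagnesium 1-methylcyclohexadecan-1-olate | CC1(O[Mg]Br)CCCCCCCCCCCCCCC1 | intermediate (not isolated)
4 | 1-methylcyclohexadecan-1-ol | CC1(O)CCCCCCCCCCCCCCC1 | intermediate
5 | 5-bromobenzene-1,3-diol (5-bromoresorcinol) | Oc1cc(O)cc(Br)c1 | starting material
6 | acetic anhydride | CC(=O)OC(C)=O | starting material
7 | 5-bromo-1,3-phenylene diacetate | CC(=O)Oc1cc(Br)cc(OC(C)=O)c1 | intermediate
8 | 1-methylcyclohexadecyloxyl radical | CC1([O])CCCCCCCCCCCCCCC1 | intermediate (not isolated)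
9 | 16-oxoheptadecyl radical | CC(=O)CCCCCCCCCCCCCC[CH2] | intermediate (not isolated)
10 | 5-(16-oxoheptadecyl)-1,3-phenylene diacetate | CC(=O)CCCCCCCCCCCCCCCc1cc(OC(C)=O)cc(OC(C)=O)c1 | intermediate
11 | Hansfordiol B, 5-(16-oxoheptadecyl)benzene-1,3-diol (achiral) | CC(=O)CCCCCCCCCCCCCCCc1cc(O)cc(O)c1 | target

## Step count and risk

Total steps: 4. Longest linear sequence: 3 (1 → 4 → 10 → 11); step 2 is a one-step side branch.

Steps most likely to fail, most risky first:

**Step 3 (ring-opening arylation).** In the unstrained 16-ring the alkoxyl radical 8 can undergo 1,5-hydrogen transfer from C4–H instead of β-scission, and for a free tertiary alkoxyl radical this may well be the faster path. PCET to a purely aliphatic O–H is also only just feasible, and nickel capture of a primary radical must outrun its reduction. The fallback avoids oxygen radicals and sets out from 4: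
- Acid-catalysed dehydration (TsOH cat., toluene, reflux) gives 1-methylcyclohexadec-1-ene F1 as an E/Z mixture. Any exocyclic isomer only regenerates 1 in the next operation.
- Ozonolysis (O3, CH2Cl2, −78 °C; PPh3) opens the ring to 16-oxoheptadecanal F2.
- Aldehyde-selective reduction (NaBH(OAc)3, THF, rt) gives 17-hydroxyheptadecan-2-one F3.
- Appel bromination (CBr4, PPh3, CH2Cl2, 0 °C) gives 17-bromoheptadecan-2-one F4.
- Nickel-catalysed reductive cross-electrophile coupling of F4 with 7 (NiI2, dtbbpy, NaI cat., Zn, DMA, 60 °C) forms the aryl–CH2 bond. The route is rejoined at 10.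

**Step 1 (Grignard addition).** The macrocyclic ketone may enolise or convert incompletely. The fallback sets out from 1:
- Wittig methylenation (Ph3PCH3Br, KOtBu, THF) gives methylidenecyclohexadecane F5.
- Mukaiyama Markovnikov hydration (Mn(dpm)3 cat., PhSiH3, O2, iPrOH, rt) gives the tertiary alcohol. The route is rejoined at 4.

**Step 4 (deacetylation).** The free resorcinol is air-sensitive as its phenoxide, and base could in principle trigger ketone self-condensation. The fallback removes all basic steps after the coupling by changing the protecting group, and sets out from 5: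
- Boc2O with DMAP (cat.) in MeCN gives 5-bromo-1,3-phenylene bis(tert-butyl carbonate) F6, which is similarly electron-poor.
- Coupling F6 with 4 under the step-3 conditions gives 5-(16-oxoheptadecyl)-1,3-phenylene bis(tert-butyl carbonate) F7.
- Acidolysis (TFA, CH2Cl2, 0 °C → rt) releases the diol directly. The route is rejoined at 11.

## Further compounds

F1 | step 3 | 1-methylcyclohexadec-1-ene (E/Z mixture, geometry irrelevant) | CC1=CCCCCCCCCCCCCCC1
F2 | step 3 | 16-oxoheptadecanal | CC(=O)CCCCCCCCCCCCCCC=O
F3 | step 3 | 17-hydroxyheptadecan-2-one | CC(=O)CCCCCCCCCCCCCCCO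
F4 | step 3 | 17-bromoheptadecan-2-one | CC(=O)CCCCCCCCCCCCCCCBr
F5 | step 1 | methylidenecyclohexadecane | C=C1CCCCCCCCCCCCCCC1
F6 | step 4 | 5-bromo-1,3-phenylene bis(tert-butyl carbonate) | CC(C)(C)OC(=O)Oc1cc(Br)cc(OC(=O)OC(C)(C)C)c1
F7 | step 4 | 5-(16-oxoheptadecyl)-1,3-phenylene bis(tert-butyl carbonate) | CC(=O)CCCCCCCCCCCCCCCc1cc(OC(=O)OC(C)(C)C)cc(OC(=O)OC(C)(C)C)c1
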